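**Plan**
- Retrosynthesis: C11=C12 is cut first (Wittig: ring-bearing C15 phosphonium salt + C15 aldehyde ester, itself cut at C11'=C12' into a C10 dial and a C5 phosphonate). Then C9=C10 (Wittig on a C9 methyl ketone) and the C3–O bond (hydroboration) are cut.
- Ring A is opened at C3=C4 and C4 is tied back to C9. This gives a 7-oxanorbornadiene, the Diels–Alder adduct of a 2-methyl-3-alkylfuran (C5–C8) and an acetylene equivalent (C4, C9). The side chain is cut at C1–C2 (furyl carbinol + allylsilane).
- Enabling feature: on ring B (O–C5–C6=C7–C8) the ring A carbon C4 at C5 and the chain carbon C9 at C8 lie on the same face, exactly like the two ends of the C4=C9 etheno bridge of a 7-oxabicyclo[2.2.1]hepta-2,5-diene.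
- Forward order: furan (future ring B) → bicycle → metathesis closes ring A and frees ring B with a C9 vinyl group → C9 ketone → C9=C10 → C3–OH → C15 salt → C30 polyene ester → aldehyde.
- Stereochemistry: the C5/C8 relation comes from the bridge and the absolute configuration from resolution of the bis-sulfone cycloadduct. C3 comes from hydroboration opposite the pseudo-axial C5 methyl, and the E-alkenes from stabilised Wittig/HWE reagents plus thermal equilibration.

Key step: step 6

Remark: locants C1–C19 and C8'–C15' follow carotenoid numbering of the target (ring A C1–C6, ring B O–C5–C6=C7–C8, chain from C9).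
Remark: cycloadduct 7 is written as the trans diastereomer with the C6 sulfonyl group endo and the C5 sulfonyl group exo; the other trans adduct, if it forms, would be removed by crystallisation before step 4, since it leads to the same diene.
Remark: dial 18 and phosphonate 19 are taken as purchasable carotenoid building blocks; all polyenes from step 13 on are handled under argon in the dark.

**Step 1**
Reactants: 1 methyl 2-methylfuran-3-carboxylate
Product: 3 2-(2-methylfuran-3-yl)propan-2-ol, via methyl ketone 2 (not isolated)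
Conditions: MeMgBr (3 equiv), THF, 0 °C → rt; aq. NH4Cl
Reagents that add atoms: methylmagnesium bromide, C[Mg]Br
Why: Double Grignard addition to an ester, in which the first equivalent gives ketone 2 and this, being more electrophilic than the ester, takes up the second methyl group at once to give the tertiary carbinol that carries the future C1 gem-dimethyl unit.

**Step 2**
Reactants: 3 2-(2-methylfuran-3-yl)propan-2-ol; 4 allyltrimethylsilane
Product: 5 2-methyl-3-(2-methylpent-4-en-2-yl)furan
Conditions: 4 (3 equiv), Ca(NTf2)2 (5 mol %), Bu4NPF6 (5 mol %), CH2Cl2, 0 °C → rt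
Reagents that add atoms: none
Why: Lewis-acid-catalysed SN1 allylation of a tertiary heterobenzylic alcohol (Hosomi–Sakurai type), in which the furan-stabilised tertiary cation is captured by the allylsilane at the exocyclic carbon with rearomatisation, creating the quaternary C1 and the pendant alkene.

**Step 3**
Reactants: 5 2-methyl-3-(2-methylpent-4-en-2-yl)furan; 6 (E)-1,2-bis(phenylsulfonyl)ethene
Product: 7 rac-(1S,4R,5R,6R)-5,6-bis(benzenesulfonyl)-1-methyl-2-(2-methylpent-4-en-2-yl)-7-oxabicyclo[2.2.1]hept-2-ene (5-exo,6-endo; racemate)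
Conditions: 6 (1.3 equiv), CH2Cl2 (2 M), rt, dark, several days
Reagents that add atoms: none
Why: Diels–Alder reaction of an electron-rich 2,3-dialkylfuran with a doubly activated acetylene-equivalent dienophile, which bonds suprafacially at the two furan α-carbons so that C4 and C9 are attached to C5 and C8 on one face of the future ring B and the two sulfonyl groups stay trans.

**Step 4**
Reactants: 7 racemic cycloadduct
Product: 8 (1S,4R,5R,6R)-5,6-bis(benzenesulfonyl)-1-methyl-2-(2-methylpent-4-en-2-yl)-7-oxabicyclo[2.2.1]hept-2-ene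
Conditions: preparative SFC, amylose tris(3,5-dimethylphenylcarbamate) phase, CO2–MeOH, 35 °C; antipodes assigned by anomalous-dispersion X-ray analysis (sulfur)
Reagents that add atoms: none
Why: Chromatographic resolution of a racemate on a chiral stationary phase, which suits this UV-active, crystalline and configurationally stable bis-sulfone and fixes the absolute configuration of C5 and C8 for the rest of the route.

**Step 5**
Reactants: 8 resolved bis-sulfone
Product: 9 (1R,4S)-1-methyl-2-(2-methylpent-4-en-2-yl)-7-oxabicyclo[2.2.1]hepta-2,5-diene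
Conditions: 6% Na(Hg), NaH2PO4, MeOH–THF, −20 → 0 °C
Reagents that add atoms: none
Why: Reductive elimination of a vicinal bis-sulfone by electron transfer (Julia-type desulfonylation) should expel two sulfinate ions and unveil the strained C4=C9 bond without touching the bridgehead stereocentres or the terminal alkene.

**Step 6**
Reactants: 9 (1R,4S)-1-methyl-2-(2-methylpent-4-en-2-yl)-7-oxabicyclo[2.2.1]hepta-2,5-diene
Product: 10 (2S,7aR)-2-ethenyl-4,4,7a-trimethyl-2,4,5,7a-tetrahydro-1-benzofuran
Conditions: RuCl2(=CHPh)(PCy3)(H2IMes) (second-generation Grubbs catalyst, 5 mol %), ethylene (1 atm), CH2Cl2 (5 mM), 25 → 40 °C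
Reagents that add atoms: none
Why: The ruthenium benzylidene exchanges onto the monosubstituted pendant alkene and the resulting C3 alkylidene adds across the strained C4=C9 bridge; cycloreversion of the ruthenacyclobutane forms C3=C4 and leaves a C9 alkylidene that is released as the vinyl group by methylene transfer, ethylene acting only as a shuttle, so the step is a net isomerisation (ethenolysis of the bridge followed by ring closure would end at the same product). The closest known reaction type is the ring-rearrangement (ring-opening/ring-closing) metathesis of 7-oxanorbornenes that carry a pendant alkene. Ring A closes in ring-closing-metathesis mode as a six-membered carbocycle through the new C3=C4 bond, while ring B is not built but set free from the bicycle as the 2,5-dihydrofuran. No stereocentre is created: C5 and C8 are the bridgeheads of 9, and because C4 and C9 were the two ends of one etheno bridge they emerge cis across the ring oxygen with the absolute configuration fixed in step 4. The step needs chemoselectivity for C4=C9 and six- rather than seven-membered closure; the first follows from strain release at the disubstituted bridge versus the trisubstituted C6=C7 bond flanked by two quaternary carbons, the second from the tether, which lets C3 reach C4 but would demand a bridged seven-membered ring to bond to C9. Ethylene and high dilution should suppress ring-opening oligomerisation.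

**Step 7**
Reactants: 10 (2S,7aR)-2-ethenyl-4,4,7a-trimethyl-2,4,5,7a-tetrahydro-1-benzofuran
Product: 11 1-[(2R,7aR)-4,4,7a-trimethyl-2,4,5,7a-tetrahydro-1-benzofuran-2-yl]ethan-1-one
Conditions: PdCl2(quinox) (5 mol %; quinox = 2-(4,5-dihydro-1,3-oxazol-2-yl)quinoline), AgSbF6 (12 mol %), aq. tBuOOH (12 equiv), CH2Cl2, 0 °C → rt
Reagents that add atoms: tert-butyl hydroperoxide, CC(C)(C)OO
Why: Peroxide-mediated Wacker-type oxidation, a catalyst-controlled Markovnikov variant suited to terminal alkenes bearing an allylic oxygen, should convert only the vinyl group into the C9 methyl ketone (its methyl becomes C19) without passing through an enol, so C8 keeps its configuration and the ring alkenes are left alone.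

**Step 8**
Reactants: 11 methyl ketone
Product: 12 ethyl (2E)-3-[(2R,7aR)-4,4,7a-trimethyl-2,4,5,7a-tetrahydro-1-benzofuran-2-yl]but-2-enoate
Conditions: Ph3P=CHCO2Et (3 equiv), toluene, 90 °C
Reagents that add atoms: ethyl (triphenyl-λ5-phosphanylidene)acetate, CCOC(=O)C=P(c1ccccc1)(c1ccccc1)c1ccccc1
Why: Wittig olefination with a stabilised phosphorane, to which α-alkoxy ketones are unusually receptive, forms C9=C10 with the ester expected mainly trans to the branched C8 substituent (E), while the neutral ylide is far too weak a base to enolise the ketone toward C8; any 9Z isomer is removed by chromatography.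

**Step 9**
Reactants: 12 dienyl ester
Product: 14 ethyl (2E)-3-[(2R,6R,7aR)-6-hydroxy-4,4,7a-trimethyl-2,4,5,6,7,7a-hexahydro-1-benzofuran-2-yl]but-2-enoate, via C3 alkylborane 13 (not isolated)
Conditions: 9-BBN (2.5 equiv), THF, 60 °C; then NaBO3·4H2O, THF–H2O, rt
Reagents that add atoms: 9-borabicyclo[3.3.1]nonane (boron of intermediate 13), B1C2CCCC1CCC2; sodium perborate (hydroxyl oxygen), [Na+].[Na+].O[B-]1(O)OO[B-](O)(O)OO1
Why: Hydroboration–oxidation with a bulky dialkylborane should place boron on C3, the alkene carbon remote from the fully substituted C5, from the face opposite the pseudo-axial C5 methyl (the ring oxygen lies in the ring A plane), and oxidation with retention then gives the C3 hydroxyl cis to the ring oxygen, the electron-poor C9=C10 and the shielded C6=C7 bonds being inert to 9-BBN.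

**Step 10**
Reactants: 14 hydroxy ester
Product: 15 (2R,6R,7aR)-2-[(2E)-4-hydroxybut-2-en-2-yl]-4,4,7a-trimethyl-2,4,5,6,7,7a-hexahydro-1-benzofuran-6-ol
Conditions: iBu2AlH (3.5 equiv), CH2Cl2, −78 °C; aq. KNaC4H4O6
Reagents that add atoms: none
Why: Aluminium hydride 1,2-reduction of an α,β-unsaturated ester delivers the primary allylic alcohol (C11) without touching the alkenes or C8.

**Step 11**
Reactants: 15 diol
Product: 16 (2R,6R,7aR)-2-[(2E)-4-bromobut-2-en-2-yl]-4,4,7a-trimethyl-2,4,5,6,7,7a-hexahydro-1-benzofuran-6-ol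
Conditions: NBS (1.3 equiv), Me2S (1.6 equiv), CH2Cl2, −20 → 0 °C
Reagents that add atoms: N-bromosuccinimide, O=C1CCC(=O)N1Br
Why: Corey–Kim halogenation converts only the allylic alcohol into the bromide by SN2 displacement of its alkoxysulfonium salt, whereas the secondary ring alcohol reverts on work-up, and the neutral conditions spare the doubly allylic C8–O bond.

**Step 12**
Reactants: 16 allylic bromide
Product: 17 {(2E)-3-[(2R,6R,7aR)-6-hydroxy-4,4,7a-trimethyl-2,4,5,6,7,7a-hexahydro-1-benzofuran-2-yl]but-2-en-1-yl}(triphenyl)phosphonium bromide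
Conditions: PPh3 (1.1 equiv), EtOAc, rt, dark
Reagents that add atoms: triphenylphosphine, c1ccc(cc1)P(c1ccccc1)c1ccccc1
Why: SN2 quaternisation of a primary allylic bromide gives the C15 Wittig salt under neutral conditions, from which it should precipitate.

**Step 13**
Reactants: 18 (2E,4E,6E)-2,7-dimethylocta-2,4,6-trienedial; 19 ethyl (2E)-4-(diethoxyphosphoryl)-2-methylbut-2-enoate
Product: 20 ethyl (2E,4E,6E,8E,10E)-2,6,11-trimethyl-12-oxododeca-2,4,6,8,10-pentaenoate
Conditions: 18 (3 equiv), 19 (1 equiv), NaOEt (1.05 equiv, slow addition), THF–EtOH, −10 °C → rt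
Reagents that add atoms: none
Why: Horner–Wadsworth–Emmons mono-olefination of a symmetrical dial used in excess forms C11'=C12' with the E preference of stabilised phosphonate anions, and the unreacted dial is recovered.

**Step 14**
Reactants: 17 C15 phosphonium bromide; 20 C15 aldehyde ester
Product: 22 ethyl (2E,4E,6E,8E,10E,12E,14E)-15-[(2R,6R,7aR)-6-hydroxy-4,4,7a-trimethyl-2,4,5,6,7,7a-hexahydro-1-benzofuran-2-yl]-2,6,11-trimethylhexadeca-2,4,6,8,10,12,14-heptaenoate, via phosphonium ylide 21 (not isolated)
Conditions: NaOEt (1.1 equiv), CH2Cl2–EtOH, 0 °C → rt; then heptane, 80 °C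
Reagents that add atoms: none
Why: Wittig reaction of the allylic ylide with the polyenal forms C11=C12 as in standard carotenoid couplings with a free 3-hydroxyl group, the related 5,6-epoxy C15 ylides showing that an oxygen at the vinylogous β-position is tolerated, and warming converts the hindered 11Z isomer into the all-E polyene.

**Step 15**
Reactants: 22 C30 ester
Product: 23 (2R,6R,7aR)-2-[(2E,4E,6E,8E,10E,12E,14E)-16-hydroxy-6,11,15-trimethylhexadeca-2,4,6,8,10,12,14-heptaen-2-yl]-4,4,7a-trimethyl-2,4,5,6,7,7a-hexahydro-1-benzofuran-6-ol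
Conditions: iBu2AlH (4 equiv), CH2Cl2, −78 → −40 °C; aq. KNaC4H4O6
Reagents that add atoms: none
Why: Aluminium hydride 1,2-reduction of the conjugated ester gives the polyenylic primary alcohol under non-acidic conditions that should not ionise the C8–O bond.

**Step 16**
Reactants: 23 C30 diol
Product: 24 (2E,4E,6E,8E,10E,12E,14E)-15-[(2R,6R,7aR)-6-hydroxy-4,4,7a-trimethyl-2,4,5,6,7,7a-hexahydro-1-benzofuran-2-yl]-2,6,11-trimethylhexadeca-2,4,6,8,10,12,14-heptaenal, i.e. (3R,5R,8R)-5,8-epoxy-3-hydroxy-5,8-dihydro-8'-apo-β-caroten-8'-al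
Conditions: activated MnO2 (20 equiv), CH2Cl2, rt, dark
Reagents that add atoms: none
Why: Manganese dioxide oxidation is selective for the allylic (polyenylic) primary alcohol and leaves the saturated secondary C3 hydroxyl and the acid-sensitive furanoid ring untouched.

**Compound list**
1 | methyl 2-methylfuran-3-carboxylate | COC(=O)c1ccoc1C | starting material
2 | 1-(2-methylfuran-3-yl)ethan-1-one | CC(=O)c1ccoc1C | intermediate (not isolated)
3 | 2-(2-methylfuran-3-yl)propan-2-ol | CC(C)(O)c1ccoc1C | intermediate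
4 | allyltrimethylsilane | C=CC[Si](C)(C)C | starting material
5 | 2-methyl-3-(2-methylpent-4-en-2-yl)furan | Cc1occc1C(C)(C)CC=C | intermediate
6 | (E)-1,2-bis(phenylsulfonyl)ethene | O=S(=O)(/C=C/S(=O)(=O)c1ccccc1)c1ccccc1 | starting material
7 | rac-(1S,4R,5R,6R)-5,6-bis(benzenesulfonyl)-1-methyl-2-(2-methylpent-4-en-2-yl)-7-oxabicyclo[2.2.1]hept-2-ene (racemate, 5-exo,6-endo, relative configuration as in 8) | O=S(=O)(c1ccccc1)C1C(S(=O)(=O)c2ccccc2)C2(C)OC1C=C2C(C)(C)CC=C | intermediate
8 | (1S,4R,5R,6R)-5,6-bis(benzenesulfonyl)-1-methyl-2-(2-methylpent-4-en-2-yl)-7-oxabicyclo[2.2.1]hept-2-ene | [C@H]1(S(=O)(=O)c3ccccc3)[C@H](S(=O)(=O)c4ccccc4)[C@@]2(C)O[C@@H]1C=C2C(C)(C)CC=C | intermediate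
9 | (1R,4S)-1-methyl-2-(2-methylpent-4-en-2-yl)-7-oxabicyclo[2.2.1]hepta-2,5-diene | C1=C[C@@]2(C)O[C@@H]1C=C2C(C)(C)CC=C | intermediate (key-step precursor)
10 | (2S,7aR)-2-ethenyl-4,4,7a-trimethyl-2,4,5,7a-tetrahydro-1-benzofuran | C=C[C@H]1C=C2C(C)(C)CC=C[C@@]2(C)O1 | intermediate (key-step product)
11 | 1-[(2R,7aR)-4,4,7a-trimethyl-2,4,5,7a-tetrahydro-1-benzofuran-2-yl]ethan-1-one | CC(=O)[C@H]1C=C2C(C)(C)CC=C[C@@]2(C)O1 | intermediate
12 | ethyl (2E)-3-[(2R,7aR)-4,4,7a-trimethyl-2,4,5,7a-tetrahydro-1-benzofuran-2-yl]but-2-enoate | CCOC(=O)/C=C(\C)[C@H]1C=C2C(C)(C)CC=C[C@@]2(C)O1 | intermediate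
13 | C3 B-alkyl-9-BBN adduct of 12 (boron on C3, on the face of the ring oxygen) | CCOC(=O)/C=C(\C)[C@H]1C=C2C(C)(C)C[C@@H](B3C4CCCC3CCC4)C[C@@]2(C)O1 | intermediate (not isolated)
14 | ethyl (2E)-3-[(2R,6R,7aR)-6-hydroxy-4,4,7a-trimethyl-2,4,5,6,7,7a-hexahydro-1-benzofuran-2-yl]but-2-enoate | CCOC(=O)/C=C(\C)[C@H]1C=C2C(C)(C)C[C@@H](O)C[C@@]2(C)O1 | intermediate
15 | (2R,6R,7aR)-2-[(2E)-4-hydroxybut-2-en-2-yl]-4,4,7a-trimethyl-2,4,5,6,7,7a-hexahydro-1-benzofuran-6-ol | OC/C=C(\C)[C@H]1C=C2C(C)(C)C[C@@H](O)C[C@@]2(C)O1 | intermediate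
16 | (2R,6R,7aR)-2-[(2E)-4-bromobut-2-en-2-yl]-4,4,7a-trimethyl-2,4,5,6,7,7a-hexahydro-1-benzofuran-6-ol | BrC/C=C(\C)[C@H]1C=C2C(C)(C)C[C@@H](O)C[C@@]2(C)O1 | intermediate
17 | {(2E)-3-[(2R,6R,7aR)-6-hydroxy-4,4,7a-trimethyl-2,4,5,6,7,7a-hexahydro-1-benzofuran-2-yl]but-2-en-1-yl}(triphenyl)phosphonium bromide | C/C(=C\C[P+](c1ccccc1)(c1ccccc1)c1ccccc1)[C@H]1C=C2C(C)(C)C[C@@H](O)C[C@@]2(C)O1.[Br-] | intermediate
18 | (2E,4E,6E)-2,7-dimethylocta-2,4,6-trienedial | O=C/C(C)=C/C=C/C=C(C)/C=O | starting material
19 | ethyl (2E)-4-(diethoxyphosphoryl)-2-methylbut-2-enoate | CCOC(=O)/C(C)=C/CP(=O)(OCC)OCC | starting material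
20 | ethyl (2E,4E,6E,8E,10E)-2,6,11-trimethyl-12-oxododeca-2,4,6,8,10-pentaenoate | CCOC(=O)/C(C)=C/C=C/C(C)=C/C=C/C=C(C)/C=O | intermediate
21 | triphenylphosphonium ylide of 17 (C11 ylide) | C/C(=C\C=P(c1ccccc1)(c1ccccc1)c1ccccc1)[C@H]1C=C2C(C)(C)C[C@@H](O)C[C@@]2(C)O1 | intermediate (not isolated)
22 | ethyl (2E,4E,6E,8E,10E,12E,14E)-15-[(2R,6R,7aR)-6-hydroxy-4,4,7a-trimethyl-2,4,5,6,7,7a-hexahydro-1-benzofuran-2-yl]-2,6,11-trimethylhexadeca-2,4,6,8,10,12,14-heptaenoate | CCOC(=O)/C(C)=C/C=C/C(C)=C/C=C/C=C(C)/C=C/C=C(\C)[C@H]1C=C2C(C)(C)C[C@@H](O)C[C@@]2(C)O1 | intermediate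
23 | (2R,6R,7aR)-2-[(2E,4E,6E,8E,10E,12E,14E)-16-hydroxy-6,11,15-trimethylhexadeca-2,4,6,8,10,12,14-heptaen-2-yl]-4,4,7a-trimethyl-2,4,5,6,7,7a-hexahydro-1-benzofuran-6-ol | OC/C(C)=C/C=C/C(C)=C/C=C/C=C(C)/C=C/C=C(\C)[C@H]1C=C2C(C)(C)C[C@@H](O)C[C@@]2(C)O1 | intermediate
24 | (3R,5R,8R)-5,8-epoxy-3-hydroxy-5,8-dihydro-8'-apo-β-caroten-8'-al (CNP0118413.1) | C\C(C=O)=C/C=C/C(C)=C/C=C/C=C(C)/C=C/C=C(\C)[C@H]1C=C2C(C)(C)C[C@@H](O)C[C@@]2(C)O1 | target

**Count**
Total steps: 16. Longest linear sequence: 15 steps (steps 1–12 and 14–16, from compound 1); step 13 is a one-step side branch.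

**Steps most likely to fail**

Step 9. Regio- and facial control of the hydroboration may be lost: the allylic ring oxygen draws boron toward C4, and the gem-dimethyl group at C1 partly shields the face that is otherwise free. The fallback replaces hydroboration by electrophilic hydration, where sterics and the inductive effect of the C5–O bond both direct the hydroxyl to C3, and corrects the configuration by inversion.
- It sets out from 12 with oxymercuration (Hg(OAc)2, THF–H2O, rt), giving the trans-hydroxymercurial of 12 (C3 hydroxyl on the methyl face, C4 acetoxymercurio group on the oxygen face) F3.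
- Demercuration in the same flask (NaBH4, aq. NaOH, 0 °C) gives ethyl (2E)-3-[(2R,6S,7aR)-6-hydroxy-4,4,7a-trimethyl-2,4,5,6,7,7a-hexahydro-1-benzofuran-2-yl]but-2-enoate F4.
- Mitsunobu inversion (4-nitrobenzoic acid, PPh3, diisopropyl azodicarboxylate, THF, 0 °C) gives the (6R)-4-nitrobenzoate of 14 F5.
- Ethanolysis (K2CO3, EtOH, rt) returns to the route at 14.

Step 7. The palladium-bound alkene may be attacked at its terminal carbon (aldehyde formation), or the cationic catalyst may ionise or isomerise the doubly allylic C8 position, eroding regiocontrol and the C8 configuration. The fallback is a radical Markovnikov hydration followed by oxidation.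
- It sets out from 10 with a Mukaiyama hydration (Co(acac)2 cat., PhSiH3, O2, iPrOH, rt), which acts on the monosubstituted alkene much faster than on the 1,2-disubstituted ring alkene. This gives 1-[(2R,7aR)-4,4,7a-trimethyl-2,4,5,7a-tetrahydro-1-benzofuran-2-yl]ethan-1-ol (both carbinol epimers) F1.
- Buffered Dess–Martin oxidation (NaHCO3, CH2Cl2, 0 °C) returns to the route at 11.

Step 8. Addition of the stabilised ylide to the hindered ketone may be so slow that enolisation toward C8 (epimerisation, double-bond migration) or poor E/Z control takes over. The fallback builds C9=C10 by acetylide addition and rearrangement.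
- It sets out from 11 with lithium ethoxyacetylide (ethoxyacetylene, n-BuLi, CeCl3, THF, −78 °C), which adds faster than it deprotonates. This gives 4-ethoxy-2-[(2R,7aR)-4,4,7a-trimethyl-2,4,5,7a-tetrahydro-1-benzofuran-2-yl]but-3-yn-2-ol (both carbinol epimers) F2.
- Meyer–Schuster rearrangement (AuCl3 5 mol %, EtOH, CH2Cl2, rt) converts F2 into the enoate and returns to the route at 12.

**Further compounds**
F1 | step 7 | 1-[(2R,7aR)-4,4,7a-trimethyl-2,4,5,7a-tetrahydro-1-benzofuran-2-yl]ethan-1-ol (both carbinol epimers) | CC(O)[C@H]1C=C2C(C)(C)CC=C[C@@]2(C)O1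
F2 | step 8 | 4-ethoxy-2-[(2R,7aR)-4,4,7a-trimethyl-2,4,5,7a-tetrahydro-1-benzofuran-2-yl]but-3-yn-2-ol (both carbinol epimers) | CCOC#CC(C)(O)[C@H]1C=C2C(C)(C)CC=C[C@@]2(C)O1
F3 | step 9 | trans-hydroxymercurial of 12 (C3 hydroxyl on the methyl face, C4 acetoxymercurio group on the oxygen face) | CCOC(=O)/C=C(\C)[C@H]1C=C2C(C)(C)C[C@H](O)C([Hg]OC(C)=O)[C@@]2(C)O1
F4 | step 9 | ethyl (2E)-3-[(2R,6S,7aR)-6-hydroxy-4,4,7a-trimethyl-2,4,5,6,7,7a-hexahydro-1-benzofuran-2-yl]but-2-enoate | CCOC(=O)/C=C(\C)[C@H]1C=C2C(C)(C)C[C@H](O)C[C@@]2(C)O1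
F5 | step 9 | (6R)-4-nitrobenzoate of 14 | CCOC(=O)/C=C(\C)[C@H]1C=C2C(C)(C)C[C@@H](OC(=O)c3ccc(cc3)[N+](=O)[O-])C[C@@]2(C)O1
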